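**Retrosynthetic overview**

1. The last bond made is the ring bond between the carbonyl carbon next to the quaternary carbon and the ring carbon that carries the single prenyl group. It is closed by a Claisen condensation of an acyclic methyl ester enolate, released in the same flask from a dearomatized 3,3-dialkyl pyran-2,4-dione.
2. That lactone comes from a flat, achiral 5-benzoyl-4-hydroxy-3-prenyl-2-pyranone and geranyl methyl carbonate by asymmetric dearomative C-3 geranylation, which sets the only stereocentre. The pyranone comes from a 1,3-diketone (6-methylhept-5-en-2-one plus methyl benzoate), a malonyl half-ester chloride and prenyl acetate.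
3. Order of rings: the pyranone ring first (step 2, a temporary ring), the carbocycle last (step 5), when ring oxygen O-1 is turned out of the ring and the side-chain CH2 on C-6 is joined to C-2.
4. Enabling feature: in the dearomatized lactone, carbonyl C-2 lies between O-1 and the quaternary C-3, so it has no α-hydrogen and cannot enolize, form a ketene or epimerize. O-1 ties C-2 to enol carbon C-6, whose side-chain CH2 is the only acidic C–H once the lactone is opened. The aromatic pyranone is inert to alkoxide, so the acyl donor is unmasked only by the dearomatization.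

Key step: step 5

Assumption: the sense of induction of the chiral diphosphine on the 3-prenyl pyronate cannot be taken from precedent; the ligand enantiomer is selected for the face of C-3 that leads to the (3S)-lactone, and exchange of the prenyl and geranyl electrophiles between steps 3 and 5 is a second way of controlling the configuration.

Remark: all β-polycarbonyl compounds are written as one tautomer; prenyl = 3-methylbut-2-en-1-yl, geranyl = (2E)-3,7-dimethylocta-2,6-dien-1-yl.

Step 1
Reactants: 1 6-methylhept-5-en-2-one; 2 methyl benzoate
Product: 3 7-methyl-1-phenyloct-6-ene-1,3-dione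
Conditions: NaH (2.2 equiv), THF, reflux, slow addition of 1; 1 M HCl
Reagents that add atoms: none
Why: Crossed Claisen condensation of a methyl ketone with a non-enolizable ester, which should acylate the methyl group because that 1,3-diketone is drained from the equilibrium as its less hindered sodium enolate; no stereocentre is formed.

Step 2
Reactants: 3 7-methyl-1-phenyloct-6-ene-1,3-dione; 4 ethyl 3-chloro-3-oxopropanoate
Product: 6 5-benzoyl-4-hydroxy-6-(4-methylpent-3-en-1-yl)-2H-pyran-2-one, via keto ester 5 (not isolated)
Conditions: MgCl2 (1.1 equiv), pyridine (2.2 equiv), CH2Cl2, 0 °C → rt; then DBU (2.5 equiv), toluene, 80 °C; 1 M HCl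
Reagents that add atoms: none
Why: Magnesium-mediated C-acylation of the 1,3-diketone at its central carbon (soft enolization) gives triacylmethane 5, which should lactonize through the oxygen of the alkanoyl carbonyl (6-exo-trig, the known base-mediated cyclization of 3,5-dioxo esters to 4-hydroxy-2-pyranones), the terminus at which aryl alkyl 1,3-diketones are normally derivatized, and the product is drained as its aromatic pyronate; no stereocentre is formed.

Step 3
Reactants: 6 5-benzoyl-4-hydroxy-6-(4-methylpent-3-en-1-yl)-2H-pyran-2-one; 7 3-methylbut-2-en-1-yl acetate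
Product: 8 5-benzoyl-4-hydroxy-3-(3-methylbut-2-en-1-yl)-6-(4-methylpent-3-en-1-yl)-2H-pyran-2-one
Conditions: Pd(PPh3)4 (3 mol%), DBU (1.1 equiv), THF, 50 °C
Reagents that add atoms: none
Why: Tsuji–Trost allylation of a 4-hydroxy-2-pyranone, known to take place at C-3 with the unsubstituted terminus of the allyl unit, here under thermodynamic control because O-prenyl ethers and any 3,3-diprenyl lactone re-ionize on zerovalent palladium and should settle to the aromatic mono-C-prenyl pyronate; no stereocentre is formed.

Step 4
Reactants: 9 geraniol
Product: 10 (2E)-3,7-dimethylocta-2,6-dien-1-yl methyl carbonate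
Conditions: ClCO2Me (1.2 equiv), pyridine, CH2Cl2, 0 °C
Reagents that add atoms: methyl chloroformate COC(Cl)=O
Why: Acylation of a primary allylic alcohol with a chloroformate, which leaves the E double bond untouched and gives the ionizable carbonate whose leaving group later delivers the methoxide needed in step 5.

Step 5
Reactants: 8 5-benzoyl-4-hydroxy-3-(3-methylbut-2-en-1-yl)-6-(4-methylpent-3-en-1-yl)-2H-pyran-2-one; 10 (2E)-3,7-dimethylocta-2,6-dien-1-yl methyl carbonate
Product: 13 kolanone, via pyrandione 11 (not isolated), via methyl ester enolate 12 (not isolated)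
Conditions: NaH (1.0 equiv), THF, 0 °C; 10 (1.15 equiv), Pd2(dba)3·CHCl3 (2.5 mol%), DACH-phenyl diphosphine ligand (7.5 mol%, antipode chosen for the (3S)-lactone 11), 0 °C → rt; then LiN(iPr)2 (2.5 equiv), −78 → 0 °C; 1 M HCl
Reagents that add atoms: none
Why: Proposed new method: the sodium pyronate of 8 should attack the π-geranyl complex formed from 10 and zerovalent palladium at C-3 (outer sphere, at the CH2 terminus), which dearomatizes the pyranone to lactone 11; the methoxide set free from the carbonate leaving group then opens this enol lactone, an acyl donor only once the ring is no longer aromatic, to ester enolate 12, and LiN(iPr)2 removes a proton from the side-chain CH2 next to the alkanoyl carbonyl, whose carbanion adds to the ester carbonyl and expels methoxide to give the dianion of 13. The closest known reaction types are, for the first stage, the palladium-catalysed asymmetric allylic alkylation of prochiral stabilized enolates (azlactones, β-keto esters) with prenyl-type electrophiles and the Tsuji–Trost C-3 allylation of 4-hydroxy-2-pyranones, and, for the second stage, the alkoxide-relayed rearrangement of enol lactones to cyclic 1,3-diones and the γ-acylation of 1,3-diketone dianions by esters. The six-membered carbocycle closes by a 6-exo-trig Claisen (Dieckmann-type) condensation. The quaternary stereocentre is set in the allylation by the chiral diphosphine ligand, which should tell the two faces of planar C-3 apart because one flank is the bare lactone unit (C-2, O-1) and the other is C-4 next to the twisted, chelated 5-benzoyl group; it cannot be lost afterwards, since the quaternary carbon has no enolizable hydrogen and the lactone carbonyl always becomes the ring carbonyl next to the prenyl-bearing carbon. The step needs C- over O-allylation with linear attack and retention of the E geometry (O-geranyl products re-ionize on palladium, whereas C-allylated 11 is withdrawn from that equilibrium by methanolysis, which should also forestall exchange of the two allyl groups), and a single site of deprotonation, secured because the quaternary carbon and the fully substituted triacylmethanide carbon leave the side-chain CH2 as the only acidic C–H.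

**Compound list**

1 | 6-methylhept-5-en-2-one | CC(C)=CCCC(C)=O | starting material
2 | methyl benzoate | COC(=O)c1ccccc1 | starting material
3 | 7-methyl-1-phenyloct-6-ene-1,3-dione | CC(C)=CCCC(=O)CC(=O)c1ccccc1 | intermediate
4 | ethyl 3-chloro-3-oxopropanoate (ethyl malonyl chloride) | CCOC(=O)CC(Cl)=O | starting material
5 | ethyl 4-benzoyl-9-methyl-3,5-dioxodec-8-enoate (triacylmethane carbon configurationally labile) | CCOC(=O)CC(=O)C(C(=O)c1ccccc1)C(=O)CCC=C(C)C | intermediate
6 | 5-benzoyl-4-hydroxy-6-(4-methylpent-3-en-1-yl)-2H-pyran-2-one | O=C1C=C(O)C(C(=O)c2ccccc2)=C(CCC=C(C)C)O1 | intermediate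
7 | 3-methylbut-2-en-1-yl acetate (prenyl acetate) | CC(C)=CCOC(C)=O | starting material
8 | 5-benzoyl-4-hydroxy-3-(3-methylbut-2-en-1-yl)-6-(4-methylpent-3-en-1-yl)-2H-pyran-2-one | O=C1C(CC=C(C)C)=C(O)C(C(=O)c2ccccc2)=C(CCC=C(C)C)O1 | intermediate
9 | geraniol, (2E)-3,7-dimethylocta-2,6-dien-1-ol | CC(C)=CCC/C(C)=C/CO | starting material
10 | (2E)-3,7-dimethylocta-2,6-dien-1-yl methyl carbonate | CC(C)=CCC/C(C)=C/COC(=O)OC | intermediate
11 | (3S)-5-benzoyl-3-[(2E)-3,7-dimethylocta-2,6-dien-1-yl]-3-(3-methylbut-2-en-1-yl)-6-(4-methylpent-3-en-1-yl)-2H-pyran-2,4(3H)-dione | CC(C)=CCC/C(C)=C/C[C@]1(CC=C(C)C)C(=O)OC(CCC=C(C)C)=C(C(=O)c2ccccc2)C1=O | intermediate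
12 | methyl (2S)-4-benzoyl-2-[(2E)-3,7-dimethylocta-2,6-dien-1-yl]-9-methyl-2-(3-methylbut-2-en-1-yl)-3,5-dioxodec-8-enoate (formed as its sodium enolate) | CC(C)=CCC/C(C)=C/C[C@](C(=O)C(C(=O)c1ccccc1)C(=O)CCC=C(C)C)(CC=C(C)C)C(=O)OC | intermediate
13 | kolanone, (R)-configured 2-benzoyl-6-geranyl-4,6-diprenylcyclohexane-1,3,5-trione written as the enol tautomer of the SMILES | CC(C)=CCC/C(C)=C/C[C@]1(CC=C(C)C)C(=O)C(CC=C(C)C)=C(O)/C(=C(\O)c2ccccc2)C1=O | target

Total step count: 5
Longest linear sequence: 4 steps (steps 1, 2, 3, 5)

**Steps most likely to fail**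

Step 5 (Proposed new method). Three processes may fail. The chiral palladium complex may discriminate the pyronate faces poorly. The C-3 allyl groups may re-ionize on zerovalent palladium before the methoxide relay has opened the lactone, which would exchange prenyl and geranyl and erode enantiomeric purity. Methoxide may attack at C-6 (vinylogous opening to a carboxylate) and not at C-2. Fallback with known chemistry, setting out from diketone 3 and coming back at ester 12 (then isolated as the neutral triketone): the quaternary carbon is made by asymmetric phase-transfer alkylation and not by dearomatization. Commercial tert-butyl methyl malonate is alkylated with prenyl bromide (NaH, THF) to tert-butyl methyl 2-(3-methylbut-2-en-1-yl)propanedioate F1. Geranyl bromide, 50% aqueous KOH, toluene, −40 °C and a C2-symmetric N-spiro binaphthyl quaternary ammonium bromide should give 1-tert-butyl 3-methyl (2R)-2-geranyl-2-prenylpropanedioate F2, the catalyst enantiomer or the order of the two alkylations being chosen accordingly. Me3SiOTf and 2,6-lutidine in CH2Cl2, then water, should remove the tert-butyl ester without protic acid and give (2S)-2-geranyl-2-(methoxycarbonyl)-5-methylhex-4-enoic acid F3. 1-Chloro-N,N,2-trimethylprop-1-en-1-amine converts it into methyl (2R)-2-(chlorocarbonyl)-2-geranyl-5-methylhex-4-enoate F4, which C-acylates 3 (MgCl2, pyridine, CH2Cl2) to give 12. LiN(iPr)2 (3 equiv), THF, −78 → 0 °C then closes the ring to 13 as in the second stage of step 5.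

Step 2. Regiocontrol of the lactonization may be lost, with ring closure of 5 through the benzoyl oxygen; O-acylation of 3 may also compete. Fallback setting out from 5 and coming back at 12: the regioisomeric lactone is used and not discarded. 4-Hydroxy-5-(5-methylhex-4-enoyl)-6-phenyl-2H-pyran-2-one F5 is prenylated under the conditions of step 3 to 4-hydroxy-5-(5-methylhex-4-enoyl)-3-(3-methylbut-2-en-1-yl)-6-phenyl-2H-pyran-2-one F6 and geranylated as in the first stage of step 5, using the appropriate enantiomer of the ligand. The dearomatized lactone (3S)-3-geranyl-5-(5-methylhex-4-enoyl)-6-phenyl-3-prenyl-2H-pyran-2,4(3H)-dione F7, not isolated, is opened by the same methoxide relay to the same ester enolate 12, because the two lactones differ only in which enol oxygen of the triacylmethane closed the ring. The approach changes from controlling the regiochemistry to making it irrelevant.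

Step 3. Over-allylation at C-3, O-allylation that does not revert, or attack at the substituted allyl terminus (reverse prenyl) may occur. Fallback setting out from 3 and coming back at 8: the prenyl group is brought in with the malonyl unit and no allylation of the heterocycle is needed. Diethyl malonate and prenyl bromide (NaOEt, EtOH) give diethyl 2-(3-methylbut-2-en-1-yl)propanedioate F8. KOH (1 equiv) in EtOH gives 2-(ethoxycarbonyl)-5-methylhex-4-enoic acid F9. 1-Chloro-N,N,2-trimethylprop-1-en-1-amine gives ethyl 2-(chlorocarbonyl)-5-methylhex-4-enoate F10. C-acylation of 3 (MgCl2, pyridine, CH2Cl2) gives ethyl 4-benzoyl-9-methyl-2-(3-methylbut-2-en-1-yl)-3,5-dioxodec-8-enoate F11, and DBU in toluene at 80 °C should close it to 8.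

**Further compounds**

F1 | step 5 | tert-butyl methyl 2-(3-methylbut-2-en-1-yl)propanedioate | COC(=O)C(CC=C(C)C)C(=O)OC(C)(C)C
F2 | step 5 | 1-tert-butyl 3-methyl (2R)-2-[(2E)-3,7-dimethylocta-2,6-dien-1-yl]-2-(3-methylbut-2-en-1-yl)propanedioate | CC(C)=CCC/C(C)=C/C[C@](C(=O)OC(C)(C)C)(CC=C(C)C)C(=O)OC
F3 | step 5 | (2S)-2-[(2E)-3,7-dimethylocta-2,6-dien-1-yl]-2-(methoxycarbonyl)-5-methylhex-4-enoic acid | CC(C)=CCC/C(C)=C/C[C@](C(=O)O)(CC=C(C)C)C(=O)OC
F4 | step 5 | methyl (2R)-2-(chlorocarbonyl)-2-[(2E)-3,7-dimethylocta-2,6-dien-1-yl]-5-methylhex-4-enoate | CC(C)=CCC/C(C)=C/C[C@](C(Cl)=O)(CC=C(C)C)C(=O)OC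
F5 | step 2 | 4-hydroxy-5-(5-methylhex-4-enoyl)-6-phenyl-2H-pyran-2-one | O=C1C=C(O)C(C(=O)CCC=C(C)C)=C(c2ccccc2)O1
F6 | step 2 | 4-hydroxy-5-(5-methylhex-4-enoyl)-3-(3-methylbut-2-en-1-yl)-6-phenyl-2H-pyran-2-one | O=C1C(CC=C(C)C)=C(O)C(C(=O)CCC=C(C)C)=C(c2ccccc2)O1
F7 | step 2 | (3S)-3-[(2E)-3,7-dimethylocta-2,6-dien-1-yl]-5-(5-methylhex-4-enoyl)-3-(3-methylbut-2-en-1-yl)-6-phenyl-2H-pyran-2,4(3H)-dione | CC(C)=CCC/C(C)=C/C[C@]1(CC=C(C)C)C(=O)OC(c2ccccc2)=C(C(=O)CCC=C(C)C)C1=O
F8 | step 3 | diethyl 2-(3-methylbut-2-en-1-yl)propanedioate | CCOC(=O)C(CC=C(C)C)C(=O)OCC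
F9 | step 3 | 2-(ethoxycarbonyl)-5-methylhex-4-enoic acid | CCOC(=O)C(CC=C(C)C)C(=O)O
F10 | step 3 | ethyl 2-(chlorocarbonyl)-5-methylhex-4-enoate | CCOC(=O)C(CC=C(C)C)C(Cl)=O
F11 | step 3 | ethyl 4-benzoyl-9-methyl-2-(3-methylbut-2-en-1-yl)-3,5-dioxodec-8-enoate | CCOC(=O)C(CC=C(C)C)C(=O)C(C(=O)c1ccccc1)C(=O)CCC=C(C)C
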